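**Retrosynthetic overview**

1. Target 30 is 1-O-acetyl-sn-glycerol acylated at O-2 by (5R,10R,13R)-labd-8-en-15-oic acid 25. The last disconnections are the glycerol ester (25 + 28, then PMB removal) and the C15 oxidation level.
2. Enabling feature: in ring A the gem-dimethyl carbon C4 and the ring-fusion carbon C5 are vicinal and flanked by C3 and C10. With C1=C2 written in and one C4 methyl raised to CHO, bonds C3–C4 and C5–C10 are the two σ-bonds of a Diels–Alder adduct between a C10=C1–C2=C3 diene and a C4=C5 enal. The tetrasubstituted C8=C9 olefin of ring B lies in the four-atom tether (C6–C9) as a cis olefin.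
3. Both rings form in one step from the acyclic tetraene aldehyde 18: ring A by the cycloaddition, ring B by closure of the tether. Afterwards CHO becomes CH3 (Wolff–Kishner) and C1=C2 is saturated together with debenzylation.
4. 18 comes from alkenyl iodide 12 and dienylstannane 17 (Stille, C9–C10). 12 comes from (R)-citronellol (C13 stereocentre; C9 from ozonolysis) by alkyne homologation, anti-carbomagnesiation/iodination (fixes the C8=C9 geometry), allylation and cross metathesis with methacrolein.
5. The glycerol unit 28 comes from (S)-glycidol.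

Key step: step 14

Remark: labdane numbering is used throughout (C1–C10 decalin, C11–C16 side chain, C17 on C8, C18/C19 on C4, C20 on C10).
Assumption: the sense of induction of the oxazaborolidinium catalyst in step 14 is taken from the accepted pre-transition-state model for 2-substituted enals; if the opposite sense were found, the (S)-catalyst would be used.

**Route**

Step 1
Reactants: 1 (R)-citronellol
Product: 2 {[(3R)-3,7-dimethyloct-6-en-1-yl]oxy}methylbenzene
Conditions: NaH, BnBr, Bu4NI (cat.), THF, 0 °C → rt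
Reagents that add atoms: benzyl bromide BrCc1ccccc1
Why: Williamson etherification of the only hydroxyl; the methyl-bearing stereocentre (C13 of the target, R) comes from the chiral pool and is not touched in any later step.

Step 2
Reactants: 2 benzyl ether
Product: 4 (4R)-6-(benzyloxy)-4-methylhexanal, via ozonide 3 (not isolated)
Conditions: O3, CH2Cl2, −78 °C; then Me2S, −78 °C → rt
Reagents that add atoms: ozone [O-][O+]=O
Why: Ozonolysis with reductive work-up (Criegee mechanism) excises the isopropylidene unit and leaves the aldehyde carbon that becomes C9.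

Step 3
Reactants: 4 aldehyde
Product: 5 {[(3R)-7,7-dibromo-3-methylhept-6-en-1-yl]oxy}methylbenzene
Conditions: CBr4, PPh3, CH2Cl2, 0 °C
Reagents that add atoms: carbon tetrabromide BrC(Br)(Br)Br
Why: First stage of the Corey–Fuchs alkyne synthesis (dibromo-olefination) under neutral conditions that the benzyl ether tolerates; the new carbon is C8.

Step 4
Reactants: 5 dibromoalkene
Product: 7 (6R)-8-(benzyloxy)-6-methyloct-2-yn-1-ol, via lithium acetylide 6 (not isolated)
Conditions: n-BuLi (2.2 equiv), THF, −78 °C; then (CH2O)n, −78 °C → rt; H2O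
Reagents that add atoms: formaldehyde (as paraformaldehyde) C=O
Why: Second stage of the Corey–Fuchs sequence (Br/Li exchange, Fritsch–Buttenberg–Wiechell rearrangement, deprotonation) gives the lithium acetylide, which is hydroxymethylated by formaldehyde to add C7.

Step 5
Reactants: 7 propargylic alcohol
Product: 9 (2Z,6R)-8-(benzyloxy)-3-iodo-2,6-dimethyloct-2-en-1-ol, via oxamagnesole 8 (not isolated)
Conditions: MeMgBr (3.5 equiv), CuI (0.2 equiv), THF, 0 °C → reflux; then I2, −78 → 0 °C
Reagents that add atoms: methylmagnesium bromide C[Mg]Br; iodine [I][I]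
Why: CuI-catalysed anti-carbomagnesiation of a 2-alkyn-1-ol puts CH3 on C8 and holds magnesium on C9 in a five-membered alkoxide chelate, so iodinolysis with retention fixes the tetrasubstituted olefin geometry (C7 cis to iodine, C17 cis to C11).

Step 6
Reactants: 9 allylic alcohol
Product: 10 {[(3R,6Z)-8-bromo-6-iodo-3,7-dimethyloct-6-en-1-yl]oxy}methylbenzene
Conditions: CBr4, PPh3, CH2Cl2, 0 °C
Reagents that add atoms: carbon tetrabromide BrC(Br)(Br)Br
Why: Appel bromination of the primary allylic alcohol by SN2 at CH2; allylic transposition is excluded because the distal olefin carbon is fully substituted.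

Step 7
Reactants: 10 allylic bromide
Product: 11 {[(3R,6Z)-6-iodo-3,7-dimethylundeca-6,10-dien-1-yl]oxy}methylbenzene
Conditions: allylMgBr (2 equiv), THF, −78 → 0 °C
Reagents that add atoms: allylmagnesium bromide C=CC[Mg]Br
Why: SN2 coupling of the allylic bromide with the allyl Grignard reagent adds C6, C5 and a sacrificial CH2; SN2′ attack at the iodine-bearing tetrasubstituted carbon is sterically blocked and the alkenyl iodide does not exchange with an allylmagnesium halide at low temperature.

Step 8
Reactants: 11 terminal alkene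
Product: 12 (2E,6Z,10R)-12-(benzyloxy)-7-iodo-2,6,10-trimethyldodeca-2,6-dienal
Conditions: methacrolein (5 equiv), second-generation Hoveyda–Grubbs catalyst [RuCl2(H2IMes)(=CH–C6H4-2-OiPr)] (5 mol%), CH2Cl2, 40 °C
Reagents that add atoms: methacrolein CC(=C)C=O
Why: Olefin cross metathesis of the terminal alkene with excess methacrolein gives the thermodynamically favoured (E)-2-methyl-2-enal (C4=C5 with C19 as CHO); the tetrasubstituted iodoalkene is inert to the ruthenium carbene.

Step 9
Reactants: 13 ethyl but-2-ynoate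
Product: 14 ethyl (2E)-3-(tributylstannyl)but-2-enoate
Conditions: Bu3SnH, LDA, THF, 0 °C; CuBr·SMe2, −78 °C; then 13, MeOH, −78 °C
Reagents that add atoms: tributyltin hydride CCCC[SnH](CCCC)CCCC
Why: Stannylcupration of the ynoate is a syn addition of Bu3Sn–Cu, and protonation of the alkenylcopper by MeOH at −78 °C, before it can isomerise through the allenoate, gives the kinetic (E)-β-stannyl enoate (Sn trans to CO2Et).

Step 10
Reactants: 14 stannyl enoate
Product: 15 (2E)-3-(tributylstannyl)but-2-en-1-ol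
Conditions: iBu2AlH (2.2 equiv), CH2Cl2, −78 °C
Reagents that add atoms: none
Why: 1,2-Reduction of the enoate by DIBAL-H at low temperature; the C–Sn bond and the olefin geometry are retained.

Step 11
Reactants: 15 stannyl allylic alcohol
Product: 16 (2E)-3-(tributylstannyl)but-2-enal
Conditions: MnO2, CH2Cl2, rt
Reagents that add atoms: none
Why: Chemoselective allylic oxidation with MnO2 under neutral conditions that avoid protodestannylation.

Step 12
Reactants: 16 stannyl enal
Product: 17 tributyl[(2E)-penta-2,4-dien-2-yl]stannane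
Conditions: Ph3PCH3Br, KOtBu, THF, 0 °C
Reagents that add atoms: methyltriphenylphosphonium bromide C[P+](c1ccccc1)(c1ccccc1)c1ccccc1.[Br-]
Why: Wittig methylenation of the enal gives the 2-stannyl diene (C20–C10=C1–C2=C3 unit) without touching the trisubstituted olefin geometry.

Step 13
Reactants: 12 alkenyl iodide enal; 17 dienylstannane
Product: 18 (2E,6Z,8E)-7-[(3R)-5-(benzyloxy)-3-methylpentyl]-2,6,8-trimethylundeca-2,6,8,10-tetraenal
Conditions: Pd(PPh3)4 (10 mol%), Cu(O2C-2-thienyl) (1.5 equiv), [NBu4][O2PPh2] (1.2 equiv), DMF, rt, dark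
Reagents that add atoms: none
Why: Copper-promoted Stille coupling (Sn→Cu transmetalation, tin scavenged as its phosphinate) joins C9 to C10 with retention at both olefins (C7 cis to C10; C9 trans to C2), and the neutral room-temperature medium should keep 18 from cyclising without the catalyst.

Step 14
Reactants: 18 tetraene aldehyde
Product: 19 (1S,4aR,8aS)-5-[(3R)-5-(benzyloxy)-3-methylpentyl]-1,4a,6-trimethyl-1,2,4a,7,8,8a-hexahydronaphthalene-1-carbaldehyde
Conditions: (R)-3,3-diphenyl-1-(2-methylphenyl)tetrahydro-1H,3H-pyrrolo[1,2-c][1,3,2]oxazaborole (0.20 equiv), HNTf2 (0.17 equiv), CH2Cl2, −78 → −20 °C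
Reagents that add atoms: none
Why: Coordination of the formyl oxygen of 18 to the boron of the chiral oxazaborolidinium ion lowers the enal LUMO, and the C10=C1–C2=C3 diene adds suprafacially across C4=C5 in a concerted, asynchronous [4+2] in which C5–C10 bonding is advanced; the closest known reaction type is the oxazaborolidinium-catalysed enantioselective intramolecular Diels–Alder reaction of 2-methyl trienals. Ring A is closed by the cycloaddition itself (new bonds C3–C4 and C5–C10), and ring B is closed at the same moment as the six-membered ring spanned by the tether C6–C7–C8–C9, in which the cis C8=C9 olefin holds C7 and C10 on one side and leaves a half-chair folding. The trans ring fusion (H-5 anti to CH3-20) follows from the endo transition state of the (E)-enal, with the formyl group and H-5 under the diene and the tether exo, together with the (E)-geometry of C10=C1 that places the tether outside and CH3-20 inside; C4 is set by the same suprafacial addition (CHO cis to H-5) and is erased in step 15. The absolute configuration is controlled by the catalyst, whose aryl group shields one face of the s-trans enal held by the formyl C–H···O contact, so that the (R)-catalyst should deliver the (5R,10R) series. The step needs endo over exo and facial selectivity, both supplied by the catalyst–enal complex, and reaction of the terminal diene only, which is secured because the alternative diene C8=C9–C10=C1 is joined to the dienophile by a two-atom tether and the (E)-C10=C1 geometry forbids 6π-electrocyclisation of the triene.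

Step 15
Reactants: 19 Diels–Alder aldehyde
Product: 21 {[(3R)-3-methyl-5-[(4aR,8aR)-2,5,5,8a-tetramethyl-3,4,4a,5,6,8a-hexahydronaphthalen-1-yl]pentyl]oxy}methylbenzene, via hydrazone 20 (not isolated)
Conditions: N2H4·H2O, KOH, diethylene glycol, 130 → 200 °C
Reagents that add atoms: none
Why: Wolff–Kishner reduction (Huang–Minlon procedure) of the neopentyl aldehyde through its hydrazone turns CHO into the second C4 methyl group; the quaternary C4 has no α-hydrogen, so nothing can epimerise, and the isolated olefins and the benzyl ether are inert to hot base.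

Step 16
Reactants: 21 diene benzyl ether
Product: 23 (3R)-3-methyl-5-[(4aR,8aR)-2,5,5,8a-tetramethyl-3,4,4a,5,6,7,8,8a-octahydronaphthalen-1-yl]pentan-1-ol, via saturated benzyl ether 22 (not isolated)
Conditions: H2 (1 atm), Pd/C, EtOAc–EtOH, rt
Reagents that add atoms: none
Why: Heterogeneous hydrogenation saturates the cis-disubstituted C1=C2 olefin and hydrogenolyses the benzyl ether, while the hindered tetrasubstituted C8=C9 olefin should not be reduced under these mild conditions.

Step 17
Reactants: 23 primary alcohol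
Product: 25 (3R)-3-methyl-5-[(4aR,8aR)-2,5,5,8a-tetramethyl-3,4,4a,5,6,7,8,8a-octahydronaphthalen-1-yl]pentanoic acid, via aldehyde 24 (not isolated)
Conditions: TEMPO (0.2 equiv), PhI(OAc)2 (2.5 equiv), MeCN–H2O, rt
Reagents that add atoms: water O
Why: TEMPO/PhI(OAc)2 oxidation in aqueous acetonitrile takes the primary alcohol through the aldehyde hydrate to the acid without an electrophilic halogen source that could attack C8=C9.

Step 18
Reactants: 26 (S)-glycidol
Product: 27 (2R)-2-{[(4-methoxybenzyl)oxy]methyl}oxirane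
Conditions: NaH, 4-MeOC6H4CH2Cl, Bu4NI (cat.), THF–DMF, 0 °C → rt
Reagents that add atoms: 4-methoxybenzyl chloride COc1ccc(CCl)cc1
Why: Williamson etherification; the Payne rearrangement of glycidol alkoxide is degenerate, so the configuration is kept and the descriptor changes to R only through the priority rules.

Step 19
Reactants: 27 PMB glycidyl ether
Product: 28 (2S)-2-hydroxy-3-[(4-methoxybenzyl)oxy]propyl acetate
Conditions: AcOH (3 equiv), CsOAc (0.2 equiv), DMF, 70 °C
Reagents that add atoms: acetic acid CC(=O)O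
Why: Carboxylate-catalysed opening of the terminal epoxide at its CH2 terminus by acetic acid; the stereocentre is not involved and becomes C2 of the sn-glycerol unit (S).

Step 20
Reactants: 25 labdenoic acid; 28 glycerol monoacetate
Product: 29 (2S)-1-(acetyloxy)-3-[(4-methoxybenzyl)oxy]propan-2-yl (3R)-3-methyl-5-[(4aR,8aR)-2,5,5,8a-tetramethyl-3,4,4a,5,6,7,8,8a-octahydronaphthalen-1-yl]pentanoate
Conditions: EDC·HCl, DMAP (0.2 equiv), CH2Cl2, 0 °C → rt
Reagents that add atoms: none
Why: Steglich esterification of the secondary hydroxyl; low temperature and sub-stoichiometric DMAP limit acetyl migration from O-1 to O-2 in 28.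

Step 21
Reactants: 29 PMB-protected glyceride
Product: 30 (2S)-1-(acetyloxy)-3-hydroxypropan-2-yl (3R)-3-methyl-5-[(4aR,8aR)-2,5,5,8a-tetramethyl-3,4,4a,5,6,7,8,8a-octahydronaphthalen-1-yl]pentanoate
Conditions: DDQ, CH2Cl2–pH 7 phosphate buffer, 0 °C
Reagents that add atoms: none
Why: Oxidative cleavage of the PMB ether by DDQ at neutral pH frees the primary hydroxyl without acid or base, which suppresses acyl migration to the 1,3-diacyl isomer; the tetrasubstituted olefin and both esters are inert.

**Compound list**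

1 | (R)-citronellol, (3R)-3,7-dimethyloct-6-en-1-ol | OCC[C@H](C)CCC=C(C)C | starting material
2 | {[(3R)-3,7-dimethyloct-6-en-1-yl]oxy}methylbenzene | c1ccccc1COCC[C@H](C)CCC=C(C)C | intermediate
3 | 3-[(3R)-5-(benzyloxy)-3-methylpentyl]-5,5-dimethyl-1,2,4-trioxolane (ozonide, ring CH configuration undefined) | c1ccccc1COCC[C@H](C)CCC1OOC(C)(C)O1 | intermediate
4 | (4R)-6-(benzyloxy)-4-methylhexanal | c1ccccc1COCC[C@H](C)CCC=O | intermediate
5 | {[(3R)-7,7-dibromo-3-methylhept-6-en-1-yl]oxy}methylbenzene | c1ccccc1COCC[C@H](C)CCC=C(Br)Br | intermediate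
6 | lithium (5R)-7-(benzyloxy)-5-methylhept-1-yn-1-ide | c1ccccc1COCC[C@H](C)CCC#C[Li] | intermediate
7 | (6R)-8-(benzyloxy)-6-methyloct-2-yn-1-ol | c1ccccc1COCC[C@H](C)CCC#CCO | intermediate
8 | 3-[(3R)-5-(benzyloxy)-3-methylpentyl]-4-methyl-2,5-dihydro-1,2-oxamagnesole | c1ccccc1COCC[C@H](C)CCC1=C(C)CO[Mg]1 | intermediate
9 | (2Z,6R)-8-(benzyloxy)-3-iodo-2,6-dimethyloct-2-en-1-ol | c1ccccc1COCC[C@H](C)CC/C(I)=C(\C)CO | intermediate
10 | {[(3R,6Z)-8-bromo-6-iodo-3,7-dimethyloct-6-en-1-yl]oxy}methylbenzene | c1ccccc1COCC[C@H](C)CC/C(I)=C(\C)CBr | intermediate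
11 | {[(3R,6Z)-6-iodo-3,7-dimethylundeca-6,10-dien-1-yl]oxy}methylbenzene | c1ccccc1COCC[C@H](C)CC/C(I)=C(\C)CCC=C | intermediate
12 | (2E,6Z,10R)-12-(benzyloxy)-7-iodo-2,6,10-trimethyldodeca-2,6-dienal | c1ccccc1COCC[C@H](C)CC/C(I)=C(\C)CC/C=C(\C)C=O | intermediate
13 | ethyl but-2-ynoate | CC#CC(=O)OCC | starting material
14 | ethyl (2E)-3-(tributylstannyl)but-2-enoate | CCCC[Sn](CCCC)(CCCC)/C(C)=C/C(=O)OCC | intermediate
15 | (2E)-3-(tributylstannyl)but-2-en-1-ol | CCCC[Sn](CCCC)(CCCC)/C(C)=C/CO | intermediate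
16 | (2E)-3-(tributylstannyl)but-2-enal | CCCC[Sn](CCCC)(CCCC)/C(C)=C/C=O | intermediate
17 | tributyl[(2E)-penta-2,4-dien-2-yl]stannane | CCCC[Sn](CCCC)(CCCC)/C(C)=C/C=C | intermediate
18 | (2E,6Z,8E)-7-[(3R)-5-(benzyloxy)-3-methylpentyl]-2,6,8-trimethylundeca-2,6,8,10-tetraenal | c1ccccc1COCC[C@H](C)CC/C(=C(\C)CC/C=C(\C)C=O)/C(C)=C/C=C | intermediate
19 | (1S,4aR,8aS)-5-[(3R)-5-(benzyloxy)-3-methylpentyl]-1,4a,6-trimethyl-1,2,4a,7,8,8a-hexahydronaphthalene-1-carbaldehyde (trans-fused; CHO cis to H-5) | c1ccccc1COCC[C@H](C)CCC1=C(C)CC[C@@H]2[C@@](C)(C=O)CC=C[C@@]12C | intermediate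
20 | hydrazone of 19 | c1ccccc1COCC[C@H](C)CCC1=C(C)CC[C@@H]2[C@@](C)(C=NN)CC=C[C@@]12C | intermediate
21 | {[(3R)-3-methyl-5-[(4aR,8aR)-2,5,5,8a-tetramethyl-3,4,4a,5,6,8a-hexahydronaphthalen-1-yl]pentyl]oxy}methylbenzene | c1ccccc1COCC[C@H](C)CCC1=C(C)CC[C@@H]2C(C)(C)CC=C[C@@]12C | intermediate
22 | {[(3R)-3-methyl-5-[(4aR,8aR)-2,5,5,8a-tetramethyl-3,4,4a,5,6,7,8,8a-octahydronaphthalen-1-yl]pentyl]oxy}methylbenzene | c1ccccc1COCC[C@H](C)CCC1=C(C)CC[C@@H]2C(C)(C)CCC[C@@]12C | intermediate
23 | (3R)-3-methyl-5-[(4aR,8aR)-2,5,5,8a-tetramethyl-3,4,4a,5,6,7,8,8a-octahydronaphthalen-1-yl]pentan-1-ol, (5R,10R,13R)-labd-8-en-15-ol | OCC[C@H](C)CCC1=C(C)CC[C@@H]2C(C)(C)CCC[C@@]12C | intermediate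
24 | (3R)-3-methyl-5-[(4aR,8aR)-2,5,5,8a-tetramethyl-3,4,4a,5,6,7,8,8a-octahydronaphthalen-1-yl]pentanal | O=CC[C@H](C)CCC1=C(C)CC[C@@H]2C(C)(C)CCC[C@@]12C | intermediate
25 | (3R)-3-methyl-5-[(4aR,8aR)-2,5,5,8a-tetramethyl-3,4,4a,5,6,7,8,8a-octahydronaphthalen-1-yl]pentanoic acid, (5R,10R,13R)-labd-8-en-15-oic acid | OC(=O)C[C@H](C)CCC1=C(C)CC[C@@H]2C(C)(C)CCC[C@@]12C | intermediate
26 | (S)-glycidol, (2S)-oxiran-2-ylmethanol | OC[C@H]1CO1 | starting material
27 | (2R)-2-{[(4-methoxybenzyl)oxy]methyl}oxirane | COc1ccc(COC[C@H]2CO2)cc1 | intermediate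
28 | (2S)-2-hydroxy-3-[(4-methoxybenzyl)oxy]propyl acetate (1-O-acetyl-3-O-PMB-sn-glycerol) | CC(=O)OC[C@H](COCc1ccc(OC)cc1)O | intermediate
29 | (2S)-1-(acetyloxy)-3-[(4-methoxybenzyl)oxy]propan-2-yl (3R)-3-methyl-5-[(4aR,8aR)-2,5,5,8a-tetramethyl-3,4,4a,5,6,7,8,8a-octahydronaphthalen-1-yl]pentanoate | CC(=O)OC[C@H](COCc1ccc(OC)cc1)OC(=O)C[C@H](C)CCC1=C(C)CC[C@@H]2C(C)(C)CCC[C@@]12C | intermediate
30 | (2S)-1-(acetyloxy)-3-hydroxypropan-2-yl (3R)-3-methyl-5-[(4aR,8aR)-2,5,5,8a-tetramethyl-3,4,4a,5,6,7,8,8a-octahydronaphthalen-1-yl]pentanoate | CC(=O)OC[C@H](CO)OC(=O)C[C@H](C)CCC1=C(C)CC[C@@H]2C(C)(C)CCC[C@@]12C | target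

**Summary**

Total step count: 21. Longest linear sequence: 15 (steps 1–8, 13–17, 20, 21).

Steps most likely to fail:

1. Step 14. The doubly hindered diene/dienophile pair (both new ring-A bonds create quaternary carbons) may react too slowly at temperatures where the catalyst keeps facial control, or the electron-rich triene may oligomerise under the acidic catalyst. The fallback moves stereocontrol to a covalently bound auxiliary on a less hindered dienophile and adds the second C4 methyl afterwards; it sets out from 11 and returns at 21. Cross metathesis of 11 with (4S)-3-acryloyl-4-benzyl-1,3-oxazolidin-2-one (second-generation Hoveyda–Grubbs catalyst) would give the (E)-enoyl imide F1. Stille coupling with 17 under the conditions of step 13 would give the tetraene imide F2. Me2AlCl (1.4 equiv, CH2Cl2, −30 °C) should then effect the auxiliary-controlled intramolecular Diels–Alder reaction (chelated s-cis imide, benzyl group shielding one face, carbonyl-endo transition state giving the trans fusion) to the adduct imide F3. LiBH4/MeOH would remove the auxiliary to give the primary alcohol F4, and Dess–Martin oxidation would give the C4–H aldehyde F5. Enolate methylation (KOtBu, MeI, THF) would install the quaternary C4 and give the methylated aldehyde F6, whose C4 configuration is irrelevant. Wolff–Kishner reduction under the conditions of step 15 then returns to 21.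

2. Step 13. Transmetalation of the α-methyl-substituted alkenylstannane onto a tetrasubstituted alkenylpalladium may be too slow, so that protodestannylation or stannane homocoupling takes over. The fallback builds the diene stepwise through an sp–sp2 coupling with little steric demand; it sets out from 12 and returns at 18. Luche reduction of 12 (NaBH4, CeCl3·7H2O, MeOH) would give the allylic alcohol F7. Sonogashira coupling with ethynyltrimethylsilane (PdCl2(PPh3)2, CuI, Et3N) would give the silylated enyne F8, and K2CO3/MeOH the terminal enyne F9. Zirconium-catalysed carboalumination (Me3Al, Cp2ZrCl2; syn addition, CH3 on C10) followed in the same flask by Pd(PPh3)4/ZnCl2-mediated coupling of the alkenylalane with vinyl bromide would give the tetraene alcohol F10. MnO2 oxidation then gives 18.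

3. Step 5. Carbomagnesiation of the internal alkynol with the weakly reactive methyl Grignard reagent may be incomplete, and the alkenylmagnesium may be protonated instead of iodinated. The fallback fixes the olefin geometry through a chelated enolate instead; it sets out from 4 and returns at 9. Reformatsky reaction of 4 with ethyl 2-bromopropanoate (Zn, THF) would give the β-hydroxy ester F11, and Dess–Martin oxidation the β-keto ester F12. NaH then Tf2O should give the chelation-controlled (Z)-enol triflate F13, and DIBAL-H the allylic alcohol triflate F14. Pd(PPh3)4/Me3SnSnMe3/LiCl would give the alkenylstannane F15, and iododestannylation (I2, CH2Cl2, 0 °C) with retention gives 9.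

Further compounds

F1 | step 14 | (4S)-4-benzyl-3-[(2E,6Z,10R)-12-(benzyloxy)-7-iodo-6,10-dimethyldodeca-2,6-dienoyl]-1,3-oxazolidin-2-one | c1ccccc1COCC[C@H](C)CC/C(I)=C(\C)CC/C=C/C(=O)N1[C@@H](Cc2ccccc2)COC1=O
F2 | step 14 | (4S)-4-benzyl-3-[(2E,6Z,8E)-7-[(3R)-5-(benzyloxy)-3-methylpentyl]-6,8-dimethylundeca-2,6,8,10-tetraenoyl]-1,3-oxazolidin-2-one | c1ccccc1COCC[C@H](C)CC/C(=C(\C)CC/C=C/C(=O)N1[C@@H](Cc2ccccc2)COC1=O)/C(C)=C/C=C
F3 | step 14 | (4S)-4-benzyl-3-{[(1S,4aR,8aR)-5-[(3R)-5-(benzyloxy)-3-methylpentyl]-4a,6-dimethyl-1,2,4a,7,8,8a-hexahydronaphthalen-1-yl]carbonyl}-1,3-oxazolidin-2-one | c1ccccc1COCC[C@H](C)CCC1=C(C)CC[C@@H]2[C@@H](C(=O)N3[C@@H](Cc4ccccc4)COC3=O)CC=C[C@@]12C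
F4 | step 14 | [(1S,4aR,8aR)-5-[(3R)-5-(benzyloxy)-3-methylpentyl]-4a,6-dimethyl-1,2,4a,7,8,8a-hexahydronaphthalen-1-yl]methanol | c1ccccc1COCC[C@H](C)CCC1=C(C)CC[C@@H]2[C@@H](CO)CC=C[C@@]12C
F5 | step 14 | (1S,4aR,8aR)-5-[(3R)-5-(benzyloxy)-3-methylpentyl]-4a,6-dimethyl-1,2,4a,7,8,8a-hexahydronaphthalene-1-carbaldehyde | c1ccccc1COCC[C@H](C)CCC1=C(C)CC[C@@H]2[C@@H](C=O)CC=C[C@@]12C
F6 | step 14 | (1R,4aR,8aS)-5-[(3R)-5-(benzyloxy)-3-methylpentyl]-1,4a,6-trimethyl-1,2,4a,7,8,8a-hexahydronaphthalene-1-carbaldehyde (C4 epimer of 19) | c1ccccc1COCC[C@H](C)CCC1=C(C)CC[C@@H]2[C@](C)(C=O)CC=C[C@@]12C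
F7 | step 13 | (2E,6Z,10R)-12-(benzyloxy)-7-iodo-2,6,10-trimethyldodeca-2,6-dien-1-ol | c1ccccc1COCC[C@H](C)CC/C(I)=C(\C)CC/C=C(\C)CO
F8 | step 13 | (2E,6Z,10R)-12-(benzyloxy)-2,6,10-trimethyl-7-[(trimethylsilyl)ethynyl]dodeca-2,6-dien-1-ol | c1ccccc1COCC[C@H](C)CC/C(C#C[Si](C)(C)C)=C(\C)CC/C=C(\C)CO
F9 | step 13 | (2E,6Z,10R)-12-(benzyloxy)-7-ethynyl-2,6,10-trimethyldodeca-2,6-dien-1-ol | c1ccccc1COCC[C@H](C)CC/C(C#C)=C(\C)CC/C=C(\C)CO
F10 | step 13 | (2E,6Z,8E)-7-[(3R)-5-(benzyloxy)-3-methylpentyl]-2,6,8-trimethylundeca-2,6,8,10-tetraen-1-ol | c1ccccc1COCC[C@H](C)CC/C(=C(\C)CC/C=C(\C)CO)/C(C)=C/C=C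
F11 | step 5 | ethyl (6R)-8-(benzyloxy)-3-hydroxy-2,6-dimethyloctanoate (C2/C3 diastereomer mixture) | c1ccccc1COCC[C@H](C)CCC(O)C(C)C(=O)OCC
F12 | step 5 | ethyl (6R)-8-(benzyloxy)-2,6-dimethyl-3-oxooctanoate | c1ccccc1COCC[C@H](C)CCC(=O)C(C)C(=O)OCC
F13 | step 5 | ethyl (2Z,6R)-8-(benzyloxy)-2,6-dimethyl-3-{[(trifluoromethyl)sulfonyl]oxy}oct-2-enoate | c1ccccc1COCC[C@H](C)CC/C(OS(=O)(=O)C(F)(F)F)=C(\C)C(=O)OCC
F14 | step 5 | (2Z,6R)-8-(benzyloxy)-1-hydroxy-2,6-dimethyloct-2-en-3-yl trifluoromethanesulfonate | c1ccccc1COCC[C@H](C)CC/C(OS(=O)(=O)C(F)(F)F)=C(\C)CO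
F15 | step 5 | (2Z,6R)-8-(benzyloxy)-2,6-dimethyl-3-(trimethylstannyl)oct-2-en-1-ol | c1ccccc1COCC[C@H](C)CC/C([Sn](C)(C)C)=C(\C)CO
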